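**Retrosynthetic overview**
1. The target is the bis-sulfate of the hydroquinone, made last by SO3·pyridine sulfation. The hydroquinone comes from BBr3 demethylation of the 2,5-dimethoxyaryl ether.
2. The dimethyl ether comes from an electrochemical Kolbe heterocoupling of two β-quaternary terpenoid acetic acids. This forms the central quaternary C–CH2–CH2–C quaternary bond.
3. The aryl-bearing acid comes from (R)-pulegone. Ring B is the pulegone ring, and C9 becomes quaternary through two enolate alkylations. Ring A is then closed by Diels–Alder. A glyoxylate carbonyl-ene reaction builds quaternary C4 together with Δ5, and deoxygenation and saponification give the acid.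
4. The second acid comes from (S)-pulegone. Two enolate alkylations build C9′, Cu-mediated conjugate addition builds the gem-dimethyl carbon C4′ and sets C5′ by equilibration, and McMurry closes ring A′ last (Δ1(10)).
5. Labels: the first unit uses C4 (quaternary, carries the linker), C5=C6, C8 (CHMe), C9 (quaternary, carries the benzyl group) and C10 (ring-fusion CH). The second unit uses the same labels with primes.

Assumption: the target is drawn as the free disulfuric acid and is isolated as its disodium salt. (R)- and (S)-pulegone are both commercial.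

---

**Step 1**
Reactants: 1 (R)-pulegone; 2 2,5-dimethoxybenzyl bromide
Product: 3 trans-6-(2,5-dimethoxybenzyl)-(R)-pulegone
Conditions: LDA, THF, −78 °C; then 2, HMPA, −78 → 0 °C
Reagents that add atoms: 2,5-dimethoxybenzyl bromide, BrCc1cc(OC)ccc1OC
Why: Kinetic enolate alkylation. C2 of pulegone is fully substituted, so LDA deprotonates only the α′ position (C6 of pulegone = C9 of the target), and the electrophile enters anti to the 5-methyl. The C6 centre is erased again in step 2.

**Step 2**
Reactants: 3; 4 iodomethane
Product: 5 6-benzyl-6-methyl-(R)-pulegone (Me trans, benzyl cis to the 5-Me)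
Conditions: LDA, THF, −78 °C; then 4, 0 °C
Reagents that add atoms: iodomethane, CI
Why: Second enolate alkylation forms quaternary C9. The tetrasubstituted enolate has its 5-Me pseudoaxial, so axial methylation occurs anti to it, which leaves the benzyl group cis to the 5-Me as in the target.

**Step 3**
Reactants: 5; 6 N-phenylbis(trifluoromethanesulfonimide)
Product: 7 dienyl triflate
Conditions: LDA, THF, −78 °C; then 6, −78 → 0 °C
Reagents that add atoms: PhNTf2, O=S(=O)(C(F)(F)F)N(c1ccccc1)S(=O)(=O)C(F)(F)F
Why: With C9 quaternary, LDA can only remove a γ-H of an isopropylidene methyl. The extended dienolate is O-triflated (enol triflate formation) to give the 2-isopropenyl cyclohexenyl triflate.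

**Step 4**
Reactants: 7
Product: 8 diene (3-benzyl-3,4-dimethyl-1-isopropenylcyclohexene)
Conditions: Pd(OAc)2, PPh3, HCO2H, Et3N, DMF, 60 °C
Reagents that add atoms: none
Why: Pd-catalysed formate reduction of the vinyl triflate (Cacchi/Tsuji-type) replaces OTf by H at C10 and leaves the 1,3-diene intact.

**Step 5**
Reactants: 8; 9 phenyl vinyl sulfone
Product: 10 Diels–Alder adduct (PhSO2 at C1, C1 epimers, tetrasubstituted C4=C5)
Conditions: 9 (5 equiv), BHT, PhMe, 150 °C, sealed tube
Reagents that add atoms: phenyl vinyl sulfone, C=CS(=O)(=O)c1ccccc1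
Why: Diels–Alder closes ring A. In the favoured half-chair of the diene, the benzyl group (cis to the 8-Me) is pseudoaxial and blocks its face. The dienophile therefore adds to C10 from the face carrying the 9-Me, which puts H10 cis to the benzyl group and C1 cis to the 9-Me as in the target. Both sulfone regioisomers give the same octalin after step 6.

**Step 6**
Reactants: 10
Product: 11 octalin (C1 unsubstituted)
Conditions: 3% Na(Hg), Na2HPO4, MeOH/THF, −20 °C → rt
Reagents that add atoms: none
Why: Reductive desulfonylation (Julia–Trost type) removes the sulfone and the C1 stereocentre with it. The tetrasubstituted alkene, the aryl ether and C10 are unaffected.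

**Step 7**
Reactants: 11; 12 ethyl glyoxylate
Product: 13 α-hydroxy ester (new quaternary C4, Δ5(6), carbinol epimers)
Conditions: 12 (50% in toluene), Me2AlCl, CH2Cl2, −78 → 0 °C
Reagents that add atoms: ethyl glyoxylate, CCOC(=O)C=O
Why: Lewis-acid carbonyl-ene reaction (Snider type). C–C bond formation at C4 with H transfer from C6 gives the C5=C6 alkene. H transfer from C10 would give a Δ5(10) alkene flanked by two quaternary carbons, which is disfavoured. The enophile attacks anti to C9 (the quaternary carbon on C10), so the new substituent lands cis to H10 as required.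

**Step 8**
Reactants: 13; 14 phenyl chlorothionoformate
Product: 15 O-phenyl thiocarbonate
Conditions: 14, DMAP, pyridine, CH2Cl2, rt → 40 °C
Reagents that add atoms: phenyl chlorothionoformate, S=C(Cl)Oc1ccccc1
Why: Acylation of the hindered but acidic α-hydroxy ester gives the Barton–McCombie precursor.

**Step 9**
Reactants: 15
Product: 16 ethyl ester
Conditions: Bu3SnH, AIBN, PhMe, 110 °C
Reagents that add atoms: none
Why: Barton–McCombie deoxygenation through the α-ester radical. The carbinol stereocentre is removed, and quaternary C4 and Δ5(6) are unaffected.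

**Step 10**
Reactants: 16
Product: 17 unit-1 acetic acid
Conditions: KOH, EtOH/H2O, reflux, 24 h; then 1 M HCl to pH 3, 0 °C
Reagents that add atoms: water, O
Why: Saponification of the neopentyl-type ethyl ester. There is no epimerisable centre α to the ester, and the aryl ethers and alkene survive brief mild acidification.

**Step 11**
Reactants: 18 (S)-pulegone; 4 iodomethane
Product: 19 trans-6-methyl-(S)-pulegone
Conditions: LDA, THF, −78 °C; then 4, 0 °C
Reagents that add atoms: iodomethane, CI
Why: Kinetic α′-enolate alkylation of pulegone. Methyl enters anti to the 5-Me, and this C6 centre is erased in the next step.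

**Step 12**
Reactants: 19; 20 methyl bromoacetate
Product: 21 6-methyl-6-(methoxycarbonylmethyl)-(S)-pulegone (CH2CO2Me trans, Me cis to the 5-Me)
Conditions: LDA, THF, −78 °C; then 20, DMPU, −78 °C → rt
Reagents that add atoms: methyl bromoacetate, COC(=O)CBr
Why: Enolate alkylation forms quaternary C9′. The cross-conjugated dienolate has its 5-Me pseudoaxial (A(1,2) strain with the 6-Me), and axial attack anti to it puts CH2CO2Me trans to the 5-Me and the 6-Me cis to it, as in the target. There is no C5′ substituent yet to block the attack face.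

**Step 13**
Reactants: 21; 22 2-(1,3-dioxolan-2-yl)ethylmagnesium bromide
Product: 23 keto acetal ester (2-CH2CO2Me trans to 3-Me; 6-[4-(1,3-dioxolan-2-yl)-2-methylbutan-2-yl] trans to 3-Me)
Conditions: (i) 22 (3 equiv), CuBr·SMe2 (1.2 equiv), TMSCl, THF, −78 → −40 °C; aq. NH4Cl; (ii) NaOMe, MeOH, rt
Reagents that add atoms: 2-(1,3-dioxolan-2-yl)ethylmagnesium bromide, Br[Mg]CCC1OCCO1
Why: Cuprate 1,4-addition to the β,β-dimethyl enone (as in the 8-phenylmenthone synthesis from pulegone) creates the gem-dimethyl carbon C4′. NaOMe equilibration of C5′, which is α to the ketone, gives the chair in which the bulky C5′ group and the 8′-Me are both equatorial and trans, as in the target.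

**Step 14**
Reactants: 23
Product: 24 keto aldehyde
Conditions: 1 M HCl, acetone, rt
Reagents that add atoms: water, O
Why: Dioxolane hydrolysis; the ketone and methyl ester are untouched.

**Step 15**
Reactants: 24
Product: 25 methyl ester of unit 2 (Δ1(10))
Conditions: TiCl3(DME)1.5, Zn–Cu, DME, reflux
Reagents that add atoms: none
Why: Intramolecular McMurry coupling closes ring A′ and places the trisubstituted alkene at C10′=C1′. No stereocentre is touched.

**Step 16**
Reactants: 25
Product: 26 unit-2 acetic acid
Conditions: KOH, MeOH/H2O, reflux; then 1 M HCl to pH 3, 0 °C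
Reagents that add atoms: water, O
Why: Saponification of the neopentyl-type methyl ester. No stereocentre is affected, and the brief mild acidification spares the trisubstituted alkene.

**Step 17**
Reactants: 17 (1 equiv); 26 (3 equiv)
Product: 27 dimethyl ether of the target's hydroquinone
Conditions: Me4N·OH (0.1 equiv), acetone, RVC(+)/RVC(−), rapid alternating polarity (50 ms), 25 mA, rt
Reagents that add atoms: none
Why: Proposed new method: waveform-controlled Kolbe heterocoupling of two different, hindered β-quaternary bicyclic terpenoid acids to join two quaternary-carbon-bearing CH2 groups. Anodic carboxylate oxidation and CO2 loss give two primary neopentyl-type CH2• radicals, which couple on the electrode surface to form the CH2–CH2 bond. Surface radical concentrations are high enough that coupling should outpace homoallyl (1,2-vinyl) shift of the C4 radical. The closest known reaction is rapid-alternating-polarity Kolbe coupling of simple acids. The excess of 26 biases the mixture toward the cross-product, and its homodimer is a non-polar by-product separable by chromatography. No stereocentre is touched, because both radicals are primary.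

**Step 18**
Reactants: 27
Product: 28 hydroquinone of the target
Conditions: BBr3, CH2Cl2, −78 → 0 °C, Ar; then quench into degassed sat. aq. NaHCO3, 0 °C
Reagents that add atoms: none
Why: Lewis-acid cleavage of the aryl methyl ethers. The bicarbonate quench avoids strong acid on the alkenes, and the oxidation-prone hydroquinone is used immediately.

**Step 19**
Reactants: 28; 29 sulfur trioxide–pyridine
Product: 30 target (bis-sulfate)
Conditions: 29 (4 equiv), pyridine, rt, 12 h; then aq. NaHCO3
Reagents that add atoms: sulfur trioxide–pyridine, O=S(=O)=O.c1ccncc1 (adds two SO3)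
Why: O-sulfation of both phenols; the isolated disodium salt is drawn as the free acid.

---

**Compound list**

1 | (5R)-5-methyl-2-(propan-2-ylidene)cyclohexanone, (R)-(+)-pulegone | C[C@@H]1CCC(=C(C)C)C(=O)C1 | starting material
2 | 2-(bromomethyl)-1,4-dimethoxybenzene | BrCc1cc(OC)ccc1OC | starting material
3 | trans-6-(2,5-dimethoxybenzyl)-(R)-pulegone | O=C1[C@@H](Cc2cc(OC)ccc2OC)[C@H](C)CCC1=C(C)C | intermediate
4 | iodomethane | CI | starting material
5 | 6-(2,5-dimethoxybenzyl)-6-methyl-(R)-pulegone (Me trans, benzyl cis to 5-Me) | O=C1[C@](C)(Cc2cc(OC)ccc2OC)[C@H](C)CCC1=C(C)C | intermediate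
6 | N-phenylbis(trifluoromethanesulfonimide) | O=S(=O)(C(F)(F)F)N(c1ccccc1)S(=O)(=O)C(F)(F)F | starting material
7 | dienyl triflate: 6-(2,5-dimethoxybenzyl)-5,6-dimethyl-2-(prop-1-en-2-yl)cyclohex-1-en-1-yl triflate | FC(F)(F)S(=O)(=O)OC1=C(C(C)=C)CC[C@@H](C)[C@@]1(C)Cc2cc(OC)ccc2OC | intermediate
8 | 3-(2,5-dimethoxybenzyl)-3,4-dimethyl-1-(prop-1-en-2-yl)cyclohex-1-ene (diene) | C=C(C)C1=C[C@](C)(Cc2cc(OC)ccc2OC)[C@H](C)CC1 | intermediate
9 | phenyl vinyl sulfone | C=CS(=O)(=O)c1ccccc1 | starting material
10 | Diels–Alder octalin, PhSO2 at C1 (C1 epimers), C4=C5, 4-Me, 9-benzyl | CC1=C2CC[C@@H](C)[C@@](C)(Cc3cc(OC)ccc3OC)[C@@H]2C(S(=O)(=O)c4ccccc4)CC1 | intermediate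
11 | octalin: C4-Me, C4=C5, 8-Me, 9-Me-9-(2,5-dimethoxybenzyl), H10 | CC1=C2CC[C@@H](C)[C@@](C)(Cc3cc(OC)ccc3OC)[C@@H]2CCC1 | intermediate
12 | ethyl glyoxylate | CCOC(=O)C=O | starting material
13 | ethyl 2-hydroxy-2-(C4 of the octalin)acetate, Δ5(6) (carbinol epimers) | C[C@@H]1CC=C2[C@@H](CCC[C@@]2(C)C(O)C(=O)OCC)[C@]1(C)Cc1cc(OC)ccc1OC | intermediate
14 | phenyl chlorothionoformate | S=C(Cl)Oc1ccccc1 | starting material
15 | O-phenyl thiocarbonate of 13 | C[C@@H]1CC=C2[C@@H](CCC[C@@]2(C)C(OC(=S)Oc3ccccc3)C(=O)OCC)[C@]1(C)Cc1cc(OC)ccc1OC | intermediate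
16 | ethyl ester of the unit-1 acid | C[C@@H]1CC=C2[C@@H](CCC[C@@]2(C)CC(=O)OCC)[C@]1(C)Cc1cc(OC)ccc1OC | intermediate
17 | unit-1 acetic acid | C[C@@H]1CC=C2[C@@H](CCC[C@@]2(C)CC(=O)O)[C@]1(C)Cc1cc(OC)ccc1OC | intermediate
18 | (5S)-5-methyl-2-(propan-2-ylidene)cyclohexanone, (S)-(−)-pulegone | C[C@H]1CCC(=C(C)C)C(=O)C1 | starting material
19 | trans-6-methyl-(S)-pulegone (6-Me trans to 5-Me) | O=C1[C@H](C)[C@@H](C)CCC1=C(C)C | intermediate
20 | methyl bromoacetate | COC(=O)CBr | starting material
21 | 6-methyl-6-(methoxycarbonylmethyl)-(S)-pulegone (CH2CO2Me trans, Me cis to 5-Me) | O=C1[C@](C)(CC(=O)OC)[C@@H](C)CCC1=C(C)C | intermediate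
22 | 2-(1,3-dioxolan-2-yl)ethylmagnesium bromide | Br[Mg]CCC1OCCO1 | starting material
23 | keto acetal ester (quaternary C9′, C5′ group trans to 8′-Me) | O=C1[C@](C)(CC(=O)OC)[C@@H](C)CC[C@@H]1C(C)(C)CCC2OCCO2 | intermediate
24 | keto aldehyde | O=C1[C@](C)(CC(=O)OC)[C@@H](C)CC[C@@H]1C(C)(C)CCC=O | intermediate
25 | methyl ester of unit 2 (Δ1(10)) | COC(=O)C[C@@]1(C)C2=CCCC(C)(C)[C@H]2CC[C@@H]1C | intermediate
26 | unit-2 acetic acid | OC(=O)C[C@@]1(C)C2=CCCC(C)(C)[C@H]2CC[C@@H]1C | intermediate
27 | dimethyl ether of the target's hydroquinone | C[C@@H]1CC=C2[C@@H](CCC[C@@]2(C)CC[C@@]2(C)C3=CCCC(C)(C)[C@H]3CC[C@@H]2C)[C@]1(C)Cc1cc(OC)ccc1OC | intermediate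
28 | hydroquinone of the target | C[C@@H]1CC=C2[C@@H](CCC[C@@]2(C)CC[C@@]2(C)C3=CCCC(C)(C)[C@H]3CC[C@@H]2C)[C@]1(C)Cc1cc(O)ccc1O | intermediate
29 | sulfur trioxide–pyridine complex | O=S(=O)=O.c1ccncc1 | starting material
30 | target (bis-sulfate) | C[C@@H]1CC=C2[C@@H](CCC[C@@]2(C)CC[C@@]2(C)C3=CCCC(C)(C)[C@H]3CC[C@@H]2C)[C@]1(C)Cc1cc(OS(=O)(=O)O)ccc1OS(=O)(=O)O | target

---

**Totals**
- Total steps: 19.
- Longest linear sequence: 13 (steps 1–10, then 17–19).

**Three steps most likely to fail**
1. **Step 17 (proposed new Kolbe heterocoupling).** The risks are statistical homodimerisation, anodic oxidation of the dimethoxyarene, and homoallyl rearrangement of the C4 neopentyl radical.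
   - Fallback (known chemistry, different approach): reduce 17 with LiAlH4 and convert the alcohol to the iodide C4–CH2CH2–I (I2, PPh3, imidazole). Alkylate the dienolate of 19 with it (LDA, DMPU) to make C9′ quaternary with the CH2CH2–C4 link. Then add 22 with Cu and equilibrate with NaOMe, hydrolyse the acetal and close ring A′ by McMurry (as in steps 13–15) to reach 27 directly.
2. **Step 7 (carbonyl-ene on the tetrasubstituted alkene).** The risks are Δ5(10) versus Δ5(6) regiochemistry, and Friedel–Crafts reaction at the dimethoxyarene.
   - Fallback: allylic oxidation of 11 (CrO3·3,5-dimethylpyrazole) to the C3-ketone enone, separated from the C6 regioisomer. Deconjugative α-alkylation of its dienolate (t-BuOK, BrCH2CO2tBu) installs quaternary C4 with Δ5(6). Wolff–Kishner reduction (N2H4, KOH, diethylene glycol, 190 °C) removes the C3 ketone and cleaves the t-butyl ester, giving 17.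
3. **Step 12 (bromoacetate alkylation of the hindered tetrasubstituted dienolate).** The risks are low yield and O-alkylation. The ester must also survive the cuprate addition in step 13.
   - Fallback: use allyl bromide in step 12. Carry the allyl group through the Cu addition and NaOMe equilibration, then convert it to CH2CO2Me (OsO4 cat., NaIO4; NaClO2, NaH2PO4; TMSCHN2) before acetal hydrolysis. The ester is then absent during the Grignard/cuprate step and the alkylation uses a more reactive electrophile.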